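**Retrosynthetic overview**
- Target ⇐ (2S)-5,7-bis-MOM flavanone. The C4 ketone is carried as a spiro-1,3-dithiane and the 4'-OH as an aryl bromide (Br→Li→B→OH) until late in the route.
- Ring C is the only ring built: intramolecular Mitsunobu etherification (O1–C2, inversion) of a symmetric triphenol/(R)-carbinol. Rings A and B come intact from phloroglucinol and a 4-bromophenyl ketone.
- C3–C4 bond: lithiated aryl-dithiane (acyl-anion equivalent) + (S)-2-(4-bromophenyl)oxirane.
- The epoxide comes from the (S)-chlorohydrin made by ketoreductase (KRED) reduction of 1-(4-bromophenyl)-2-chloroethanone, the only stereocentre-forming step.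
- The aryl dithiane comes from phloroglucinol tris-MOM ether by three successive directed ortho-metalations (prenyl, prenyl, dithianyl).

Assumption: the target is the (2S) enantiomer encoded by the SMILES, and a commercial (S)-selective (anti-Prelog) KRED from a screening panel accepts the α-chloro aryl ketone. "Prenyl" = 3-methylbut-2-en-1-yl.

---

**Step 1**
Reactants: 1 phloroglucinol; 2 chloromethyl methyl ether (MOMCl)
Product: 3 1,3,5-tris(methoxymethoxy)benzene
Conditions: NaH, MOMCl, DMF, 0 °C→rt
Reagents that add atoms: MOMCl, COCCl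
Why: Williamson-type O-alkylation of the triphenoxide; the MOM ethers later serve as ortho-directing groups.

**Step 2**
Reactants: 3; 4 prenyl bromide
Product: 5 1,3,5-tris(methoxymethoxy)-2-prenylbenzene
Conditions: n-BuLi, THF, 0 °C→rt; CuI (cat.), 4, −78 °C→rt
Reagents that add atoms: prenyl bromide, CC(C)=CCBr
Why: Directed ortho-metalation between two OMOM groups (all three ring CH are equivalent) followed by Cu-mediated SN2 allylation gives only the linear C-prenyl product.

**Step 3**
Reactants: 5; 4 prenyl bromide
Product: 6 1,3,5-tris(methoxymethoxy)-2,4-diprenylbenzene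
Conditions: n-BuLi, TMEDA, THF, 0 °C; CuI (cat.), 4, −78 °C→rt
Reagents that add atoms: prenyl bromide, CC(C)=CCBr
Why: Second directed ortho-metalation/allylation; the two remaining ring positions are equivalent and each is flanked by two OMOM groups, so one regioisomer forms.

**Step 4**
Reactants: 6; 7 1,3-dithiane (converted just before use into 2-chloro-1,3-dithiane)
Product: 8 2-[2,4,6-tris(methoxymethoxy)-3,5-diprenylphenyl]-1,3-dithiane
Conditions: (i) n-BuLi, TMEDA, THF, 0 °C; (ii) MgBr2·OEt2, −20 °C; (iii) 2-chloro-1,3-dithiane [from 7, NCS, PhMe, rt], −40 °C→rt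
Reagents that add atoms: 2-chloro-1,3-dithiane, ClC1SCCCS1 (from 1,3-dithiane, C1CSCSC1)
Why: Directed ortho-metalation at the last ring CH, Li→Mg transmetalation and capture of the aryl Grignard by the dithianylium equivalent install the masked C4 carbonyl without acid, so MOM ethers and prenyl groups are untouched.

**Step 5**
Reactants: 9 1-(4-bromophenyl)-2-chloroethan-1-one
Product: 10 (S)-1-(4-bromophenyl)-2-chloroethan-1-ol
Conditions: (S)-selective ketoreductase (KRED, NADPH-dependent alcohol dehydrogenase), NADP+ (cat.), i-PrOH (15% v/v), KPi buffer pH 7.0, 30 °C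
Reagents that add atoms: none
Why: Biocatalytic asymmetric ketone reduction; the enzyme delivers hydride from NADPH to one face of the aryl chloromethyl ketone (typically >99% ee for this substrate class), setting the only stereocentre as (S).

**Step 6**
Reactants: 10
Product: 11 (S)-2-(4-bromophenyl)oxirane
Conditions: K2CO3, MeOH, 0 °C→rt
Reagents that add atoms: none
Why: Intramolecular Williamson etherification at the CH2Cl carbon; no bond to the stereocentre is broken, so (S) is retained.

**Step 7**
Reactants: 8; 11
Product: 12 (R)-1-(4-bromophenyl)-2-{2-[2,4,6-tris(methoxymethoxy)-3,5-diprenylphenyl]-1,3-dithian-2-yl}ethan-1-ol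
Conditions: 8, n-BuLi (1.0 equiv), THF, −30 °C; then 11, DMPU, −30→0 °C
Reagents that add atoms: none
Why: Corey–Seebach umpolung; the 2-lithio-2-aryl-dithiane opens the epoxide at the unhindered CH2 terminus, so the benzylic C–O bond and its configuration are retained (the descriptor becomes R only because CIP priorities change).

**Step 8**
Reactants: 12
Product: 13 2-{2-[(2R)-2-(4-bromophenyl)-2-hydroxyethyl]-1,3-dithian-2-yl}-4,6-diprenylbenzene-1,3,5-triol
Conditions: 3 M aq. HCl–MeOH (1:5), rt→40 °C, Ar; crude product used directly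
Reagents that add atoms: none
Why: Acid-catalysed MOM acetal hydrolysis; the dithiane, aryl bromide and prenyl groups tolerate dilute methanolic HCl, and the 4-bromophenyl carbinol cannot ionise, so the stereocentre is safe.

**Step 9**
Reactants: 13
Product: 14 (2S)-2-(4-bromophenyl)-6,8-diprenylspiro[chromane-4,2'-[1,3]dithiane]-5,7-diol
Conditions: PPh3, DIAD, THF (0.02 M), 0 °C→rt
Reagents that add atoms: none
Why: Intramolecular Mitsunobu etherification (6-exo-tet SN2) with inversion, (R)-carbinol → (S)-C2; the electron-poor 4-bromophenyl group disfavours SN1 leakage, the dithiane blocks β-elimination to a chalcone, and the two ortho-phenols are symmetry-equivalent so only one chroman can form.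

**Step 10**
Reactants: 14; 2 MOMCl
Product: 15 (2S)-2-(4-bromophenyl)-5,7-bis(methoxymethoxy)-6,8-diprenylspiro[chromane-4,2'-[1,3]dithiane]
Conditions: NaH, MOMCl, DMF, 0 °C→rt
Reagents that add atoms: MOMCl, COCCl
Why: Phenol O-alkylation; both A-ring phenols are masked again so the organolithium and MeI steps that follow meet no acidic or nucleophilic A-ring OH.

**Step 11**
Reactants: 15
Product: 16 4-[(2S)-5,7-bis(methoxymethoxy)-6,8-diprenylspiro[chromane-4,2'-[1,3]dithian]-2-yl]phenol
Conditions: t-BuLi (2.1 equiv), THF, −78 °C; B(OMe)3, −78 °C→rt; then 30% H2O2, aq. NaOH, 0 °C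
Reagents that add atoms: hydrogen peroxide, OO (B(OMe)3, COB(OC)OC, is only a transient carrier)
Why: Br/Li exchange, borylation and oxidative ipso-hydroxylation convert the bromide into the 4'-phenol; with C4 still a dithiane there is no carbonyl, so the basic conditions cannot open the pyran ring or epimerise C2.

**Step 12**
Reactants: 16
Product: 17 (2S)-2-(4-hydroxyphenyl)-5,7-bis(methoxymethoxy)-6,8-diprenylchroman-4-one
Conditions: MeI, CaCO3, MeCN–H2O (9:1), 45 °C
Reagents that add atoms: water, O
Why: S-alkylative dithiane hydrolysis under near-neutral, non-oxidative conditions unmasks the C4 ketone without touching the prenyl alkenes, MOM ethers, the un-ionised phenol or C2.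

**Step 13**
Reactants: 17
Product: 18 (2S)-6,8-diprenylnaringenin
Conditions: HCl (1.25 M in MeOH), rt→40 °C
Reagents that add atoms: none
Why: Mild acid hydrolysis of the two MOM acetals; flavanone racemisation is base-mediated (via the chalcone) and does not occur under dilute acid, and cool, short exposure avoids cyclisation of prenyl onto the phenols.

---

**Compound list**

1 | phloroglucinol | Oc1cc(O)cc(O)c1 | starting material
2 | chloromethyl methyl ether (MOMCl) | COCCl | starting material
3 | 1,3,5-tris(methoxymethoxy)benzene | COCOc1cc(OCOC)cc(OCOC)c1 | intermediate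
4 | prenyl bromide (1-bromo-3-methylbut-2-ene) | CC(C)=CCBr | starting material
5 | 1,3,5-tris(methoxymethoxy)-2-prenylbenzene | COCOc1cc(OCOC)c(CC=C(C)C)c(OCOC)c1 | intermediate
6 | 1,3,5-tris(methoxymethoxy)-2,4-diprenylbenzene | COCOc1cc(OCOC)c(CC=C(C)C)c(OCOC)c1CC=C(C)C | intermediate
7 | 1,3-dithiane | C1CSCSC1 | starting material
8 | 2-[2,4,6-tris(methoxymethoxy)-3,5-diprenylphenyl]-1,3-dithiane | COCOc1c(CC=C(C)C)c(OCOC)c(CC=C(C)C)c(OCOC)c1C1SCCCS1 | intermediate
9 | 1-(4-bromophenyl)-2-chloroethan-1-one | O=C(CCl)c1ccc(Br)cc1 | starting material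
10 | (S)-1-(4-bromophenyl)-2-chloroethan-1-ol | O[C@H](CCl)c1ccc(Br)cc1 | intermediate
11 | (S)-2-(4-bromophenyl)oxirane | Brc1ccc([C@H]2CO2)cc1 | intermediate
12 | (R)-1-(4-bromophenyl)-2-{2-[2,4,6-tris(methoxymethoxy)-3,5-diprenylphenyl]-1,3-dithian-2-yl}ethan-1-ol | COCOc1c(CC=C(C)C)c(OCOC)c(CC=C(C)C)c(OCOC)c1C1(C[C@@H](O)c2ccc(Br)cc2)SCCCS1 | intermediate
13 | 2-{2-[(2R)-2-(4-bromophenyl)-2-hydroxyethyl]-1,3-dithian-2-yl}-4,6-diprenylbenzene-1,3,5-triol | Oc1c(CC=C(C)C)c(O)c(CC=C(C)C)c(O)c1C1(C[C@@H](O)c2ccc(Br)cc2)SCCCS1 | intermediate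
14 | (2S)-2-(4-bromophenyl)-6,8-diprenylspiro[chromane-4,2'-[1,3]dithiane]-5,7-diol | CC(C)=CCc1c(O)c(CC=C(C)C)c2c(c1O)C1(SCCCS1)C[C@@H](c1ccc(Br)cc1)O2 | intermediate
15 | (2S)-2-(4-bromophenyl)-5,7-bis(methoxymethoxy)-6,8-diprenylspiro[chromane-4,2'-[1,3]dithiane] | CC(C)=CCc1c(OCOC)c(CC=C(C)C)c2c(c1OCOC)C1(SCCCS1)C[C@@H](c1ccc(Br)cc1)O2 | intermediate
16 | 4-[(2S)-5,7-bis(methoxymethoxy)-6,8-diprenylspiro[chromane-4,2'-[1,3]dithian]-2-yl]phenol | CC(C)=CCc1c(OCOC)c(CC=C(C)C)c2c(c1OCOC)C1(SCCCS1)C[C@@H](c1ccc(O)cc1)O2 | intermediate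
17 | (2S)-2-(4-hydroxyphenyl)-5,7-bis(methoxymethoxy)-6,8-diprenylchroman-4-one | CC(C)=CCc1c(OCOC)c(CC=C(C)C)c2c(c1OCOC)C(=O)C[C@@H](c1ccc(O)cc1)O2 | intermediate
18 | (2S)-6,8-diprenylnaringenin | CC(C)=CCc1c(O)c(CC=C(C)C)c2c(c1O)C(=O)C[C@@H](c1ccc(O)cc1)O2 | target

---

**Totals**
- Total steps: 13.
- Longest linear sequence: 11 (steps 1–4, then 7–13); the epoxide branch (steps 5–6) joins at step 7.

**Three steps most likely to fail**
1. **Step 7** (very hindered tertiary dithiane anion + epoxide may be sluggish or give some benzylic opening). Fallback: change the electrophile class. Silylate chlorohydrin 10, convert it to the primary iodide (Finkelstein), alkylate the dithiane anion by SN2, then desilylate to reach 12.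
2. **Step 9** (Mitsunobu on an air-sensitive triphenol; elimination to a styrene or intermolecular etherification may compete). Fallback: a two-step net-retention closure. Make the enantiomeric carbinol with an (R)-selective (Prelog) KRED in step 5, convert the alcohol to the benzylic chloride with inversion (Appel), then close the ring with Cs2CO3 (second inversion) to the same (2S)-chroman.
3. **Step 4** (2-chloro-1,3-dithiane is unstable and the aryl Grignard is di-ortho-substituted). Fallback: quench the aryl-lithium with DMF to the tris-MOM benzaldehyde and build the acyl-anion equivalent from the aldehyde instead, either by dithioacetalisation with propane-1,3-dithiol under a mild neutral catalyst or as the α-morpholino nitrile.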